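**Route proposal for CNP0233452.1, (2R,3R)-3,5,7-trihydroxy-2-(4-methoxy-3-prenylphenyl)-8-prenylchroman-4-one (19)**

Abbreviations and numbering: prenyl = 3-methylbut-2-en-1-yl; TIPS = triisopropylsilyl. Atom numbers (O1, C2, C3, C4, C4a, C5–C8, C8a, primed numbers for ring B) follow flavonoid numbering.

## Analysis of the target

Compound 19 is a dihydroflavonol: a chroman-4-one (rings A and C) with an aryl group (ring B) on C2 and a hydroxyl on C3. Ring A is a phloroglucinol-type ring with free hydroxyls on C5 and C7 and a prenyl group on C8. Ring B is a 4-methoxyphenyl ring with a second prenyl group on C3'. The two stereocentres C2 and C3 are adjacent and both R, so the aryl group and the hydroxyl are trans on ring C (both equatorial, H2 and H3 anti). The sensitive groups are: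
- the two trisubstituted alkenes, which are attacked by acid (hydration, chroman formation with the C7 hydroxyl) and by electrophilic oxidants;
- the β-aryloxy ketone, which base opens to a chalcone with loss of the C2 configuration;
- the α-ketol at C3, which can epimerise and is oxidised to the flavonol.

The synthesis is hard for three reasons: the ring A prenyl group must sit on C8 and not C6, the trans ketol must be made as one enantiomer without oxidants that attack the alkenes, and ring C must be closed without strong acid or base. The plan rests on one feature of ring A: C4a is the only hydrogen-bearing carbon ortho to O1, because C8 on the other side carries the prenyl group. C4a also lies between the oxygen-bearing carbons C8a and C5 and para to the C7 oxygen, so a carboxyl group tethered through O1–C2–C3 can reach only this strongly activated carbon.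

## Retrosynthetic reasoning

**19 back to 17 (unmasking).** The free phenols and the C3 hydroxyl are revealed last. Going backwards, the C3 hydroxyl is capped as the acetate 18, and the two phenols of 18 are capped as TIPS ethers in 17. No skeletal bond is cut. The forward steps must remove three groups without base strong enough to open ring C and without acid that would cyclise a prenyl group onto the C7 hydroxyl. The acetate is kept to the end because an α-acyloxy ketone is cleaved by very mild methanolysis.

**17 back to 15 (C4–C4a, the key disconnection).** Cutting the bond between the carbonyl carbon C4 and C4a opens ring C to the open-chain 3-aryloxy-2-acetoxy acid 15, activated in the flask as acyl chloride 16. The cut is made here because both stereocentres then lie in an acyclic chain that can be taken from one epoxide, and because the tether leaves the acyl group no other arene carbon to attack. The forward reaction closes ring C and forms one C–C bond. It must be mild enough to spare two prenyl groups and a benzylic aryl ether. The acetate on the C3 oxygen is chosen because an electron-poor acyloxy group makes loss of CO from the acylium ion less favourable than an ether or silyl ether would.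

**15 back to 13 (functional group changes).** Acid 15 comes from hydroxy acid 14 by acetylation, and 14 from methyl ester 13 by saponification. Because this saponification is needed, TIPS and not tert-butyldimethylsilyl is used on ring A: aryl tert-butyldimethylsilyl ethers would not survive the hydroxide step or the preceding phenoxide step, whereas electron-rich aryl TIPS ethers should.

**13 back to 9 and 12 (O1–C2).** Cutting the benzylic C–O bond gives the trans-glycidic ester 9 and the phenol 12. In the forward direction the phenoxide of 12 attacks the benzylic epoxide carbon with inversion, and the ester-bearing carbon keeps its oxygen. One resolved epoxide therefore delivers both stereocentres of 19 with the correct relative and absolute configuration: (2R,3S) in 9 becomes (2R,3R) in 13. This step also fixes the regiochemistry of ring A, since O1 is the only free oxygen of 12 and its prenyl-bearing neighbour becomes C8.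

**9 back to 6 and 7 (epoxide).** The glycidic ester is cut at the epoxide C–C and C–O bonds to aldehyde 6 and methyl chloroacetate 7, a Darzens condensation giving racemate 8. An enzymatic kinetic resolution of 8 gives 9. A condensation is preferred to an alkene epoxidation because it uses no electrophilic oxidant, which would attack the prenyl alkene first.

**6 back to 1 and 3 (aryl–prenyl bond on ring B).** The C3'–CH2 bond is cut to an aryl anion equivalent and prenyl bromide 3. The aryl anion is the aryllithium 4, made from bromide 2, the dimethyl acetal of the commercial aldehyde 1. The acetal is needed only to carry the aldehyde through the metalation; it is removed in the work-up, via 5.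

**12 back to 10 and 3 (ring A).** Phenol 12 comes from 2-prenylphloroglucinol 11 by silylation of two of its three hydroxyls, and 11 from phloroglucinol 10 and prenyl bromide 3 by C-alkylation. The three ring carbons of 10 are equivalent, so mono-prenylation gives one isomer. In 11 the two hydroxyls next to the prenyl group are equivalent and the third is the least hindered, so any order of two silylations converges on 12.

## Alternatives that were turned down

**Alternative 1: both prenyl groups by oxygen-to-carbon sigmatropic shifts.**
- Disconnection: the two aryl–CH2 bonds (C8–CH2 and C3'–CH2) are cut, leading back to the diether A1, which has a prenyl ether on O5 and a 1,1-dimethylallyl ether on O4'.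
- Forward key step: heating A1 with a europium Lewis acid such as Eu(fod)3 (fod = 6,6,7,7,8,8,8-heptafluoro-2,2-dimethyloctane-3,5-dionate). On ring A a Claisen shift to C6 followed by a Cope shift to C8 is expected; on ring B a Claisen shift to C3'. The product is A2, and no ring closes.
- For: no acid-sensitive prenyl group is present while the core is built, and both are installed in one operation. This is stronger than the chosen route, which carries the alkenes through ten steps.
- Against: the four oxygens on C3, C5, C7 and C4' must each carry a different group. The reverse-prenyl ether of A1 costs extra steps, and A2 still needs selective 4'-O-methylation and desilylation. The enantiopure dihydroflavonol core must come from a separate asymmetric sequence. The cascade on ring A can stop at the C6 stage, and heating a β-aryloxy ketone that now carries a free C5 hydroxyl invites ring opening at C2.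
- Comparison: the chosen route offers a fixed C8 regiochemistry (by construction of phenol 12) and both stereocentres from one epoxide, in fewer steps.

**Alternative 2: ring closure by an intramolecular silyl benzoin reaction.**
- Disconnection: the C3–C4 bond, leading back to the racemic aldehyde A3, which carries an aroylsilane at the future C4.
- Forward key step: a chiral lithium dialkyl phosphite, (RO)2POLi, adds to the acylsilane. Brook rearrangement gives a silyloxy carbanion that adds to the aldehyde. Silyl transfer and loss of the catalyst give A4; C2 is set by dynamic kinetic resolution of the epimerisable aldehyde.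
- For: a catalytic asymmetric C–C bond formation that would set both stereocentres without a resolution, under basic and non-acidic conditions that suit the prenyl groups. On yield ceiling and on mildness of ring closure this is stronger than the chosen route.
- Against: the intramolecular, dynamic version on an α-aryloxy-α-aryl aldehyde has no close precedent and would be method development at the decisive step. The aroylsilane must be installed on a ring carbon flanked by two oxygen substituents. The cis/trans outcome is not secured. The methoxymethyl groups of A4 must finally be removed with acid next to two prenyl groups.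
- Comparison: the chosen route accepts a resolution in exchange for a ring closure of a known type whose regiochemistry is forced by the tether.

**Alternative 3: ring A grown on a chiral pyranone by cycloaddition.**
- Disconnection: the C5–C4a and C8–C8a bonds, leading back to the iodo-dihydropyranone A5 and the prenyl-bearing bis(silyloxy)diene A6.
- Forward key step: Diels–Alder addition of A6 across the C4a=C8a bond of A5, then loss of hydrogen iodide and methanol to aromatise, giving A7 with free C5 and C7 hydroxyls.
- For: the substitution pattern of ring A, including the C8 prenyl group, is written into an acyclic diene, so no phloroglucinol prenylation or statistical protection is needed and the phenols arrive free. On these points it is stronger than steps 5 and 6 of the chosen route.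
- Against: A5 needs its own multi-step asymmetric synthesis with the trans C2/C3 relationship. The terminally substituted diene A6 is sensitive and its geometry matters. The cycloaddition forms a bond at the hindered iodine-bearing carbon, and the elimination steps put the C2–O1 bond at risk.
- Comparison: the chosen route builds the same ring from commodity arenes and concentrates its risk in a single, well-understood acylation.

Key step: step 10

Remark on the chemistry: the lipase of step 4 is assumed to keep, for the prenylated substrate 8, the enantiomer preference known for the parent 3-(4-methoxyphenyl)glycidic ester, so that the (2R,3S)-ester is the one left unhydrolysed.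

## Route

Step 1
Reactants: 1 3-bromo-4-methoxybenzaldehyde
Product: 2 2-bromo-4-(dimethoxymethyl)-1-methoxybenzene
Conditions: HC(OMe)3, p-TsOH·H2O (cat.), MeOH, rt
Reagents that add atoms: trimethyl orthoformate, COC(OC)OC
Why: Acid-catalysed acetal formation, driven by the orthoformate as water scavenger; it masks the aldehyde against the organolithium of the next step.

Step 2
Reactants: 2 2-bromo-4-(dimethoxymethyl)-1-methoxybenzene; 3 prenyl bromide (1-bromo-3-methylbut-2-ene)
Product: 6 4-methoxy-3-(3-methylbut-2-en-1-yl)benzaldehyde, via aryllithium 4 (not isolated), via prenylated dimethyl acetal 5 (not isolated)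
Conditions: n-BuLi, THF, −78 °C; CuBr·SMe2 (10 mol%), 3, −78 → 0 °C; then 1 M HCl, THF, rt
Reagents that add atoms: water, O
Why: Bromine–lithium exchange followed by copper-catalysed allylic substitution at the primary carbon of 3 (SN2 rather than SN2′, since the γ-carbon is fully substituted); dilute acid in the work-up hydrolyses the dimethyl acetal without affecting the trisubstituted alkene.

Step 3
Reactants: 6 4-methoxy-3-(3-methylbut-2-en-1-yl)benzaldehyde; 7 methyl chloroacetate
Product: 8 methyl trans-3-[4-methoxy-3-(3-methylbut-2-en-1-yl)phenyl]oxirane-2-carboxylate (racemate)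
Conditions: NaOMe, MeOH, −10 °C → rt
Reagents that add atoms: none
Why: Darzens glycidic ester condensation: the chloroacetate enolate adds to the aldehyde and the chlorohydrin alkoxide closes by intramolecular SN2; the aldol step is reversible and the anti aldolate cyclises faster, so the trans epoxide should predominate, as for 4-methoxybenzaldehyde; C2 and C3 are set only relative to each other.

Step 4
Reactants: 8 methyl trans-3-[4-methoxy-3-(3-methylbut-2-en-1-yl)phenyl]oxirane-2-carboxylate (racemate)
Product: 9 methyl (2R,3S)-3-[4-methoxy-3-(3-methylbut-2-en-1-yl)phenyl]oxirane-2-carboxylate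
Conditions: Serratia marcescens lipase, toluene/phosphate buffer pH 7.5, 30 °C, stopped shortly after half conversion
Reagents that add atoms: none
Why: Enzymatic kinetic resolution by enantioselective ester hydrolysis, the reaction type established for trans-3-arylglycidic esters; the lipase should hydrolyse the (2S,3R)-ester to the water-soluble acid and leave 9 in the organic phase, which fixes the absolute configuration of both stereocentres.

Step 5
Reactants: 10 phloroglucinol (benzene-1,3,5-triol); 3 prenyl bromide
Product: 11 2-(3-methylbut-2-en-1-yl)benzene-1,3,5-triol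
Conditions: 10% aq. KOH, 10 in excess (3 equiv), 0 °C → rt
Reagents that add atoms: none
Why: C-alkylation of the ambident phloroglucinolate in water, where hydrogen bonding to oxygen directs the primary allylic halide to carbon; the three ring carbons of 10 are equivalent, and the excess of 10 limits double prenylation.

Step 6
Reactants: 11 2-(3-methylbut-2-en-1-yl)benzene-1,3,5-triol
Product: 12 2-(3-methylbut-2-en-1-yl)-3,5-bis(triisopropylsilyloxy)phenol
Conditions: TIPSCl (2.05 equiv), imidazole, DMF, 0 °C → rt
Reagents that add atoms: chlorotriisopropylsilane, CC(C)[Si](Cl)(C(C)C)C(C)C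
Why: O-silylation under steric control: the hydroxyl para to the prenyl group is the most accessible and the two ortho hydroxyls are equivalent, so either order of two silylations gives 12, while the third silylation next to the prenyl group and a TIPS ether is slow.

Step 7
Reactants: 9 methyl (2R,3S)-3-[4-methoxy-3-(3-methylbut-2-en-1-yl)phenyl]oxirane-2-carboxylate; 12 2-(3-methylbut-2-en-1-yl)-3,5-bis(triisopropylsilyloxy)phenol
Product: 13 methyl (2R,3R)-2-hydroxy-3-[4-methoxy-3-(3-methylbut-2-en-1-yl)phenyl]-3-[2-(3-methylbut-2-en-1-yl)-3,5-bis(triisopropylsilyloxy)phenoxy]propanoate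
Conditions: NaH (0.25 equiv), 12 (1.1 equiv), DMF, 0 → 50 °C
Reagents that add atoms: none
Why: Base-catalysed SN2 opening of an epoxide by a phenoxide, the reaction type known for trans-3-aryl glycidic esters and glycidols; the phenoxide attacks the benzylic carbon from the side opposite the epoxide oxygen, so C3 goes from S to R while C2 keeps its oxygen and its R configuration, and catalytic base leaves the product as the neutral alcohol.

Step 8
Reactants: 13 methyl (2R,3R)-2-hydroxy-3-[4-methoxy-3-(3-methylbut-2-en-1-yl)phenyl]-3-[2-(3-methylbut-2-en-1-yl)-3,5-bis(triisopropylsilyloxy)phenoxy]propanoate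
Product: 14 (2R,3R)-2-hydroxy-3-[4-methoxy-3-(3-methylbut-2-en-1-yl)phenyl]-3-[2-(3-methylbut-2-en-1-yl)-3,5-bis(triisopropylsilyloxy)phenoxy]propanoic acid
Conditions: LiOH·H2O, THF/H2O, 0 °C; then 0.5 M HCl to pH 3–4, 0 °C
Reagents that add atoms: lithium hydroxide, [Li+].[OH-]
Why: Saponification of an α-hydroxy methyl ester, which is fast in the cold because of the α-oxygen; electron-rich aryl TIPS ethers should tolerate cold LiOH, and neither stereocentre is acidic in the carboxylate.

Step 9
Reactants: 14 (2R,3R)-2-hydroxy-3-[4-methoxy-3-(3-methylbut-2-en-1-yl)phenyl]-3-[2-(3-methylbut-2-en-1-yl)-3,5-bis(triisopropylsilyloxy)phenoxy]propanoic acid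
Product: 15 (2R,3R)-2-acetoxy-3-[4-methoxy-3-(3-methylbut-2-en-1-yl)phenyl]-3-[2-(3-methylbut-2-en-1-yl)-3,5-bis(triisopropylsilyloxy)phenoxy]propanoic acid
Conditions: Ac2O, pyridine, DMAP (cat.), CH2Cl2, 0 °C → rt; then H2O/THF
Reagents that add atoms: acetic anhydride, CC(=O)OC(C)=O
Why: O-acetylation of the only free hydroxyl; the mixed anhydride that forms at the carboxyl group is hydrolysed in the aqueous work-up, and the weak base does not epimerise C2.

Step 10
Reactants: 15 (2R,3R)-2-acetoxy-3-[4-methoxy-3-(3-methylbut-2-en-1-yl)phenyl]-3-[2-(3-methylbut-2-en-1-yl)-3,5-bis(triisopropylsilyloxy)phenoxy]propanoic acid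
Product: 17 (2R,3R)-3-acetoxy-2-[4-methoxy-3-(3-methylbut-2-en-1-yl)phenyl]-8-(3-methylbut-2-en-1-yl)-5,7-bis(triisopropylsilyloxy)chroman-4-one, via acyl chloride 16 (not isolated)
Conditions: 1-chloro-N,N,2-trimethylprop-1-en-1-amine (1.0 equiv), CH2Cl2, 0 °C → rt; then AgOTf, 2,6-di-tert-butyl-4-methylpyridine, 4 Å MS, CH2Cl2 (0.005 M), −78 → −30 °C
Reagents that add atoms: none
Why: The chloroenamine converts the acid into acyl chloride 16 under neutral conditions with only an amide as by-product, so neither the prenyl groups nor the stereocentre next to the carboxyl group meet acid or base. AgOTf then abstracts chloride, and the acylium ion, held as a five-membered acetoxonium ion by the neighbouring acetate, is attacked by C4a of ring A; the arenium ion loses its proton to the hindered pyridine. The closest known reaction type is the intramolecular Friedel-Crafts acylation of 3-aryloxypropanoic acids to chroman-4-ones, combined with silver-promoted acylation of activated arenes by acyl chlorides. The six-membered ring C closes in a 6-exo mode with respect to the acyl electrophile, and the C4a–C8a bond of the arene becomes part of the ring. No stereocentre is formed: C2 and C3 are carried over from 15, and no base strong enough to form a ketene is present, so C3 stays intact. Site selectivity is needed between C4a and the other free ring A carbon (C6, between the two silyloxy groups); the tether through O1 reaches only C4a, which is ortho to O1 and to the C5 oxygen and para to the C7 oxygen. Chemoselectivity over the two prenyl alkenes is secured because acylating them would require rings of eight or more members, and because the pyridine removes triflic acid as it forms at low temperature. The electron-poor acetate on the C3 oxygen disfavours loss of CO from the acylium ion, and the use of exactly one equivalent of chloroenamine avoids a keteniminium salt that could add to the alkenes.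

Step 11
Reactants: 17 (2R,3R)-3-acetoxy-2-[4-methoxy-3-(3-methylbut-2-en-1-yl)phenyl]-8-(3-methylbut-2-en-1-yl)-5,7-bis(triisopropylsilyloxy)chroman-4-one
Product: 18 (2R,3R)-3-acetoxy-5,7-dihydroxy-2-[4-methoxy-3-(3-methylbut-2-en-1-yl)phenyl]-8-(3-methylbut-2-en-1-yl)chroman-4-one
Conditions: TBAF, AcOH (1:1), THF, 0 °C
Reagents that add atoms: none
Why: Fluoride-induced cleavage of aryl silyl ethers; the phenoxides ortho and para to the ketone are good leaving groups from silicon, and acetic acid protonates them at once, so the β-aryloxy ketone and the acetate are not exposed to base.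

Step 12
Reactants: 18 (2R,3R)-3-acetoxy-5,7-dihydroxy-2-[4-methoxy-3-(3-methylbut-2-en-1-yl)phenyl]-8-(3-methylbut-2-en-1-yl)chroman-4-one
Product: 19 (2R,3R)-3,5,7-trihydroxy-2-[4-methoxy-3-(3-methylbut-2-en-1-yl)phenyl]-8-(3-methylbut-2-en-1-yl)chroman-4-one (target)
Conditions: K2CO3 (0.3 equiv), degassed MeOH, 0 °C, Ar; then pH 7 buffer
Reagents that add atoms: none
Why: Base-catalysed transesterification (methanolysis) of an α-acyloxy ketone, which the adjacent carbonyl group activates; the substoichiometric carbonate is buffered by the acidic C7 phenol, the cold oxygen-free medium protects the ketol, and the trans arrangement is also the more stable one at C3.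

## Compound list

1 | 3-bromo-4-methoxybenzaldehyde | COc1ccc(C=O)cc1Br | starting material
2 | 2-bromo-4-(dimethoxymethyl)-1-methoxybenzene | COc1ccc(C(OC)OC)cc1Br | intermediate
3 | prenyl bromide (1-bromo-3-methylbut-2-ene) | CC(C)=CCBr | starting material
4 | [5-(dimethoxymethyl)-2-methoxyphenyl]lithium | COc1ccc(C(OC)OC)cc1[Li] | intermediate
5 | 4-(dimethoxymethyl)-1-methoxy-2-(3-methylbut-2-en-1-yl)benzene | COc1ccc(C(OC)OC)cc1CC=C(C)C | intermediate
6 | 4-methoxy-3-(3-methylbut-2-en-1-yl)benzaldehyde | COc1ccc(C=O)cc1CC=C(C)C | intermediate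
7 | methyl chloroacetate | COC(=O)CCl | starting material
8 | methyl trans-3-[4-methoxy-3-(3-methylbut-2-en-1-yl)phenyl]oxirane-2-carboxylate (racemate; one enantiomer drawn to show the trans relative configuration) | COC(=O)[C@@H]1O[C@H]1c1ccc(OC)c(CC=C(C)C)c1 | intermediate
9 | methyl (2R,3S)-3-[4-methoxy-3-(3-methylbut-2-en-1-yl)phenyl]oxirane-2-carboxylate | COC(=O)[C@@H]1O[C@H]1c1ccc(OC)c(CC=C(C)C)c1 | intermediate
10 | phloroglucinol (benzene-1,3,5-triol) | Oc1cc(O)cc(O)c1 | starting material
11 | 2-(3-methylbut-2-en-1-yl)benzene-1,3,5-triol | CC(C)=CCc1c(O)cc(O)cc1O | intermediate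
12 | 2-(3-methylbut-2-en-1-yl)-3,5-bis(triisopropylsilyloxy)phenol | CC(C)=CCc1c(O)cc(O[Si](C(C)C)(C(C)C)C(C)C)cc1O[Si](C(C)C)(C(C)C)C(C)C | intermediate
13 | methyl (2R,3R)-2-hydroxy-3-[4-methoxy-3-(3-methylbut-2-en-1-yl)phenyl]-3-[2-(3-methylbut-2-en-1-yl)-3,5-bis(triisopropylsilyloxy)phenoxy]propanoate | COc1ccc([C@@H](Oc2c(CC=C(C)C)c(O[Si](C(C)C)(C(C)C)C(C)C)cc(O[Si](C(C)C)(C(C)C)C(C)C)c2)[C@@H](O)C(=O)OC)cc1CC=C(C)C | intermediate
14 | (2R,3R)-2-hydroxy-3-[4-methoxy-3-(3-methylbut-2-en-1-yl)phenyl]-3-[2-(3-methylbut-2-en-1-yl)-3,5-bis(triisopropylsilyloxy)phenoxy]propanoic acid | COc1ccc([C@@H](Oc2c(CC=C(C)C)c(O[Si](C(C)C)(C(C)C)C(C)C)cc(O[Si](C(C)C)(C(C)C)C(C)C)c2)[C@@H](O)C(=O)O)cc1CC=C(C)C | intermediate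
15 | (2R,3R)-2-acetoxy-3-[4-methoxy-3-(3-methylbut-2-en-1-yl)phenyl]-3-[2-(3-methylbut-2-en-1-yl)-3,5-bis(triisopropylsilyloxy)phenoxy]propanoic acid | COc1ccc([C@@H](Oc2c(CC=C(C)C)c(O[Si](C(C)C)(C(C)C)C(C)C)cc(O[Si](C(C)C)(C(C)C)C(C)C)c2)[C@@H](OC(C)=O)C(=O)O)cc1CC=C(C)C | intermediate
16 | (2R,3R)-2-acetoxy-3-[4-methoxy-3-(3-methylbut-2-en-1-yl)phenyl]-3-[2-(3-methylbut-2-en-1-yl)-3,5-bis(triisopropylsilyloxy)phenoxy]propanoyl chloride | COc1ccc([C@@H](Oc2c(CC=C(C)C)c(O[Si](C(C)C)(C(C)C)C(C)C)cc(O[Si](C(C)C)(C(C)C)C(C)C)c2)[C@@H](OC(C)=O)C(=O)Cl)cc1CC=C(C)C | intermediate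
17 | (2R,3R)-3-acetoxy-2-[4-methoxy-3-(3-methylbut-2-en-1-yl)phenyl]-8-(3-methylbut-2-en-1-yl)-5,7-bis(triisopropylsilyloxy)chroman-4-one | COc1ccc([C@H]2Oc3c(CC=C(C)C)c(O[Si](C(C)C)(C(C)C)C(C)C)cc(O[Si](C(C)C)(C(C)C)C(C)C)c3C(=O)[C@@H]2OC(C)=O)cc1CC=C(C)C | intermediate
18 | (2R,3R)-3-acetoxy-5,7-dihydroxy-2-[4-methoxy-3-(3-methylbut-2-en-1-yl)phenyl]-8-(3-methylbut-2-en-1-yl)chroman-4-one | COc1ccc([C@H]2Oc3c(CC=C(C)C)c(O)cc(O)c3C(=O)[C@@H]2OC(C)=O)cc1CC=C(C)C | intermediate
19 | (2R,3R)-3,5,7-trihydroxy-2-[4-methoxy-3-(3-methylbut-2-en-1-yl)phenyl]-8-(3-methylbut-2-en-1-yl)chroman-4-one | COc1ccc([C@H]2Oc3c(CC=C(C)C)c(O)cc(O)c3C(=O)[C@@H]2O)cc1CC=C(C)C | target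

## Step count and risks

Total: 12 steps. Longest linear sequence: 10 steps (1, 2, 3, 4, 7, 8, 9, 10, 11, 12 from compound 1); steps 5 and 6 form the ring A branch that joins at step 7.

**Step 10 (key step).** The most likely failure is ionisation outrunning ring closure. Possible paths are loss of CO from the α-oxygenated acylium ion, heterolysis of the benzylic C2–O1 bond (a 4-alkoxybenzylic ether) with loss of configuration or fragmentation, and slow attack at a carbon flanked by a bulky silyloxy group, which gives the alkenes time to react. Partial loss of the C5 silyl group would not matter, since step 11 removes both.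

Fallback: from 15, replace the acylium ion by an activated amide, which cannot lose CO. Coupling of 15 with dimethylamine (EDC·HCl, HOBt, iPr2NEt, CH2Cl2) gives (2R,3R)-2-acetoxy-N,N-dimethyl-3-[4-methoxy-3-(3-methylbut-2-en-1-yl)phenyl]-3-[2-(3-methylbut-2-en-1-yl)-3,5-bis(triisopropylsilyloxy)phenoxy]propanamide F1. Activation with Tf2O and 2-chloropyridine in CH2Cl2 at −78 → 0 °C should give, by a Vilsmeier-Haack-type intramolecular attack of C4a on the iminium carbon, the cyclic 3-acetoxy-4-(dimethyliminio)chroman triflate F2. Aqueous NaHCO3 hydrolyses F2 to 17, where the route is rejoined.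

**Step 7.** Because the aryl group is strongly donating, the epoxide may open through an ion pair and not by clean backside attack, which would erode the inversion at the benzylic carbon. The hindered phenoxide may also attack the ester carbonyl, be alkylated at carbon, or exchange silyl groups. A diastereomer formed here would have to be separated at the stage of 13, since later equilibration at C3 would turn it into the enantiomeric series.

Fallback: from 9, remove the ester before the ether is formed. NaBH4 in MeOH at 0 °C reduces 9 to [(2S,3S)-3-[4-methoxy-3-(3-methylbut-2-en-1-yl)phenyl]oxiran-2-yl]methanol F3. The phenoxide of 12 opens F3 at the benzylic carbon, under the catalytic sodium phenoxide conditions of step 7 or in aqueous NaOH (the medium in which 3-aryl glycidols are known to be opened by phenols), to give (2S,3R)-3-[4-methoxy-3-(3-methylbut-2-en-1-yl)phenyl]-3-[2-(3-methylbut-2-en-1-yl)-3,5-bis(triisopropylsilyloxy)phenoxy]propane-1,2-diol F4. Selective oxidation of the primary alcohol of F4 (TEMPO cat., PhI(OAc)2, MeCN/pH 7 buffer) gives acid 14 directly, which rejoins the route and bypasses step 8.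

**Step 4.** The enzyme may discriminate poorly between the enantiomers of the prenylated substrate or hydrolyse it slowly, and a resolution can in any case deliver at most half of the material.

Fallback: from 6, make the epoxide by asymmetric nucleophilic epoxidation, which cannot touch the electron-rich prenyl alkene. Olefination of 6 with trimethyl phosphonoacetate (NaH, THF, 0 °C) gives methyl (E)-3-[4-methoxy-3-(3-methylbut-2-en-1-yl)phenyl]prop-2-enoate F5. Conjugate epoxidation of F5 with t-BuOOH, catalysed by Y(OiPr)3, a chiral 2,2'-biaryldiol and Ph3AsO, with the ligand enantiomer chosen for the (2R,3S) product, gives 9 directly and bypasses steps 3 and 4.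

**Step 6 (together with step 5).** Both steps can give statistical mixtures: double prenylation in step 5, and mono- or tris-silylated material (or the wrong bis-silyl isomer) in step 6.

Fallback: from 10, reverse the order. Bis-silylation of 10 (TIPSCl, imidazole, DMF), whose three hydroxyls are equivalent, gives 3,5-bis(triisopropylsilyloxy)phenol F6 as the only possible bis-silyl isomer. The sodium phenoxide of F6 (NaH, toluene) is then prenylated with 3 at an ortho carbon; the non-polar medium favours ortho C-alkylation through the tight ion pair, and both ortho positions are equivalent. This gives 12.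

**Step 12.** Even mild base may open ring C (epimerising C2), epimerise C3, or in the presence of air oxidise the ketol to the flavonol.

Fallback: from 14, carry a chloroacetate, which is removed by a neutral nucleophile, in place of the acetate.
- Chloroacetic anhydride and pyridine convert 14 into (2R,3R)-2-(2-chloroacetoxy)-3-[4-methoxy-3-(3-methylbut-2-en-1-yl)phenyl]-3-[2-(3-methylbut-2-en-1-yl)-3,5-bis(triisopropylsilyloxy)phenoxy]propanoic acid F7.
- The conditions of step 10 give the corresponding (2R,3R)-2-(2-chloroacetoxy)propanoyl chloride F8 and then (2R,3R)-3-(2-chloroacetoxy)-2-[4-methoxy-3-(3-methylbut-2-en-1-yl)phenyl]-8-(3-methylbut-2-en-1-yl)-5,7-bis(triisopropylsilyloxy)chroman-4-one F9.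
- Thiourea and NaHCO3 in EtOH at 40 °C remove the chloroacetyl group to give (2R,3R)-3-hydroxy-2-[4-methoxy-3-(3-methylbut-2-en-1-yl)phenyl]-8-(3-methylbut-2-en-1-yl)-5,7-bis(triisopropylsilyloxy)chroman-4-one F10.
- TBAF/AcOH as in step 11 then gives 19.

## Further compounds

F1 | step 10 | (2R,3R)-2-acetoxy-N,N-dimethyl-3-[4-methoxy-3-(3-methylbut-2-en-1-yl)phenyl]-3-[2-(3-methylbut-2-en-1-yl)-3,5-bis(triisopropylsilyloxy)phenoxy]propanamide | COc1ccc([C@@H](Oc2c(CC=C(C)C)c(O[Si](C(C)C)(C(C)C)C(C)C)cc(O[Si](C(C)C)(C(C)C)C(C)C)c2)[C@@H](OC(C)=O)C(=O)N(C)C)cc1CC=C(C)C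
F2 | step 10 | 3-acetoxy-4-(dimethyliminio)-2-[4-methoxy-3-(3-methylbut-2-en-1-yl)phenyl]-8-(3-methylbut-2-en-1-yl)-5,7-bis(triisopropylsilyloxy)chroman triflate (spatial arrangement at C2 and C3 as in 17) | COc1ccc([C@H]2Oc3c(CC=C(C)C)c(O[Si](C(C)C)(C(C)C)C(C)C)cc(O[Si](C(C)C)(C(C)C)C(C)C)c3C(=[N+](C)C)[C@@H]2OC(C)=O)cc1CC=C(C)C.[O-]S(=O)(=O)C(F)(F)F
F3 | step 7 | [(2S,3S)-3-[4-methoxy-3-(3-methylbut-2-en-1-yl)phenyl]oxiran-2-yl]methanol | OC[C@@H]1O[C@H]1c1ccc(OC)c(CC=C(C)C)c1
F4 | step 7 | (2S,3R)-3-[4-methoxy-3-(3-methylbut-2-en-1-yl)phenyl]-3-[2-(3-methylbut-2-en-1-yl)-3,5-bis(triisopropylsilyloxy)phenoxy]propane-1,2-diol | COc1ccc([C@@H](Oc2c(CC=C(C)C)c(O[Si](C(C)C)(C(C)C)C(C)C)cc(O[Si](C(C)C)(C(C)C)C(C)C)c2)[C@@H](O)CO)cc1CC=C(C)C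
F5 | step 4 | methyl (E)-3-[4-methoxy-3-(3-methylbut-2-en-1-yl)phenyl]prop-2-enoate | COC(=O)/C=C/c1ccc(OC)c(CC=C(C)C)c1
F6 | step 6 | 3,5-bis(triisopropylsilyloxy)phenol | Oc1cc(O[Si](C(C)C)(C(C)C)C(C)C)cc(O[Si](C(C)C)(C(C)C)C(C)C)c1
F7 | step 12 | (2R,3R)-2-(2-chloroacetoxy)-3-[4-methoxy-3-(3-methylbut-2-en-1-yl)phenyl]-3-[2-(3-methylbut-2-en-1-yl)-3,5-bis(triisopropylsilyloxy)phenoxy]propanoic acid | COc1ccc([C@@H](Oc2c(CC=C(C)C)c(O[Si](C(C)C)(C(C)C)C(C)C)cc(O[Si](C(C)C)(C(C)C)C(C)C)c2)[C@@H](OC(=O)CCl)C(=O)O)cc1CC=C(C)C
F8 | step 12 | (2R,3R)-2-(2-chloroacetoxy)-3-[4-methoxy-3-(3-methylbut-2-en-1-yl)phenyl]-3-[2-(3-methylbut-2-en-1-yl)-3,5-bis(triisopropylsilyloxy)phenoxy]propanoyl chloride | COc1ccc([C@@H](Oc2c(CC=C(C)C)c(O[Si](C(C)C)(C(C)C)C(C)C)cc(O[Si](C(C)C)(C(C)C)C(C)C)c2)[C@@H](OC(=O)CCl)C(=O)Cl)cc1CC=C(C)C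
F9 | step 12 | (2R,3R)-3-(2-chloroacetoxy)-2-[4-methoxy-3-(3-methylbut-2-en-1-yl)phenyl]-8-(3-methylbut-2-en-1-yl)-5,7-bis(triisopropylsilyloxy)chroman-4-one | COc1ccc([C@H]2Oc3c(CC=C(C)C)c(O[Si](C(C)C)(C(C)C)C(C)C)cc(O[Si](C(C)C)(C(C)C)C(C)C)c3C(=O)[C@@H]2OC(=O)CCl)cc1CC=C(C)C
F10 | step 12 | (2R,3R)-3-hydroxy-2-[4-methoxy-3-(3-methylbut-2-en-1-yl)phenyl]-8-(3-methylbut-2-en-1-yl)-5,7-bis(triisopropylsilyloxy)chroman-4-one | COc1ccc([C@H]2Oc3c(CC=C(C)C)c(O[Si](C(C)C)(C(C)C)C(C)C)cc(O[Si](C(C)C)(C(C)C)C(C)C)c3C(=O)[C@@H]2O)cc1CC=C(C)C
A1 | alternative 1 | (2R,3R)-3,7-bis(tert-butyldimethylsilyloxy)-5-(3-methylbut-2-en-1-yloxy)-2-[4-(2-methylbut-3-en-2-yloxy)phenyl]chroman-4-one | C=CC(C)(C)Oc1ccc([C@H]2Oc3cc(O[Si](C)(C)C(C)(C)C)cc(OCC=C(C)C)c3C(=O)[C@@H]2O[Si](C)(C)C(C)(C)C)cc1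
A2 | alternative 1 | (2R,3R)-3,7-bis(tert-butyldimethylsilyloxy)-5-hydroxy-2-[4-hydroxy-3-(3-methylbut-2-en-1-yl)phenyl]-8-(3-methylbut-2-en-1-yl)chroman-4-one | Oc1ccc([C@H]2Oc3c(CC=C(C)C)c(O[Si](C)(C)C(C)(C)C)cc(O)c3C(=O)[C@@H]2O[Si](C)(C)C(C)(C)C)cc1CC=C(C)C
A3 | alternative 2 | 2-[3,5-bis(methoxymethoxy)-2-(3-methylbut-2-en-1-yl)-6-(triethylsilylcarbonyl)phenoxy]-2-[4-methoxy-3-(3-methylbut-2-en-1-yl)phenyl]acetaldehyde (racemic) | COc1ccc(C(C=O)Oc2c(CC=C(C)C)c(OCOC)cc(OCOC)c2C(=O)[Si](CC)(CC)CC)cc1CC=C(C)C
A4 | alternative 2 | (2R,3R)-5,7-bis(methoxymethoxy)-2-[4-methoxy-3-(3-methylbut-2-en-1-yl)phenyl]-8-(3-methylbut-2-en-1-yl)-3-(triethylsilyloxy)chroman-4-one | COc1ccc([C@H]2Oc3c(CC=C(C)C)c(OCOC)cc(OCOC)c3C(=O)[C@@H]2O[Si](CC)(CC)CC)cc1CC=C(C)C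
A5 | alternative 3 | (2R,3R)-3-(tert-butyldimethylsilyloxy)-5-iodo-2-[4-methoxy-3-(3-methylbut-2-en-1-yl)phenyl]-2,3-dihydro-4H-pyran-4-one | COc1ccc([C@H]2OC=C(I)C(=O)[C@@H]2O[Si](C)(C)C(C)(C)C)cc1CC=C(C)C
A6 | alternative 3 | 1-methoxy-7-methyl-1,3-bis(trimethylsilyloxy)octa-1,3,6-triene | COC(O[Si](C)(C)C)=CC(O[Si](C)(C)C)=CCC=C(C)C
A7 | alternative 3 | (2R,3R)-3-(tert-butyldimethylsilyloxy)-5,7-dihydroxy-2-[4-methoxy-3-(3-methylbut-2-en-1-yl)phenyl]-8-(3-methylbut-2-en-1-yl)chroman-4-one | COc1ccc([C@H]2Oc3c(CC=C(C)C)c(O)cc(O)c3C(=O)[C@@H]2O[Si](C)(C)C(C)(C)C)cc1CC=C(C)C
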